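## Retrosynthetic overview

1. Target 19 comes from britannilactone 18 by double isobutyrylation at O–C1 and O–C6. C4 is carried unchanged from (S)-citronellic acid.
2. The feature used is cyclohexene ring B (C5–C10), cis-fused at C7–C8 to the α-methylene-γ-butyrolactone (O, C8, C7, C11=C13, C12=O). This is the retron of an allene + aldehyde + CO (2+2+1). One step forms C7–C8, C11–C12 and C12–O, closes both rings and sets C7/C8, starting from the acyclic allenyl aldehyde 16.
3. Ring B is a "benzene dihydrate" (C6–O, C8–O, C5=C10). Cyclic C6 or C8 ketones would aromatise, so ring B is closed last, at its final oxidation level.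
4. 16 comes from lactol 12 and propargyl boronate 13 (C7, C11, C13; the catalyst sets C6). The Z-C5=C10 bond is locked in δ-lactone 11, made from acid dianion 5 (C5) and ketone 6 (C10, C14, C9, C8).
5. Ring order: a temporary δ-lactone (steps 4–5) is opened in step 7, then ring B and the γ-lactone form together in step 10.

Key step: step 10

Remark on numbering (eudesmane numbering is used throughout):
- C1 is the side-chain CH2O; C2 and C3 are the side-chain CH2 groups.
- C4 is the side-chain stereocentre and carries CH3 C15.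
- C5=C10 is the ring alkene; C10 carries CH3 C14.
- C6 is the CH–O(acyl) carbon; C7 and C8 are the ring-fusion carbons (C8–O); C9 is the ring CH2.
- C11=C13 is the exocyclic methylene; C12 is the lactone C=O.
- Compounds 1, 6 and 13 are taken as commercial.

## Route

Step 1
Reactants: 1 (S)-citronellic acid
Product: 3 (3S)-6-hydroxy-3-methylhexanoic acid, via aldehyde acid 2 (not isolated)
Conditions: O3, CH2Cl2–MeOH, −78 °C; then NaBH4 (excess), −78 °C to rt; acidic work-up
Reagents that add atoms: ozone [O-][O+]=O
Why: Ozonolysis with reductive work-up cleaves the only C=C bond and gives the C1 primary alcohol, while the carboxylate and the C4 stereocentre are not touched.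

Step 2
Reactants: 3 (3S)-6-hydroxy-3-methylhexanoic acid
Product: 5 (3S)-6-(tert-butyldiphenylsilyloxy)-3-methylhexanoic acid, via silyl ester 4 (not isolated)
Conditions: TBDPSCl (2.2 equiv), imidazole, DMF, rt; then THF–H2O–AcOH (cat.), rt
Reagents that add atoms: tert-butyl(chloro)diphenylsilane (TBDPSCl) CC(C)(C)[Si](Cl)(c1ccccc1)c1ccccc1
Why: This is a standard silyl ether formation, and the labile silyl ester hydrolyses selectively, so O–C1 carries a group that survives base, hydride, hydrogenolysis and Mo(0).

Step 3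
Reactants: 5 (3S)-6-(tert-butyldiphenylsilyloxy)-3-methylhexanoic acid; 6 4-(benzyloxy)butan-2-one
Product: 7 5-(benzyloxy)-3-hydroxy-3-methyl-2-[(2S)-5-(tert-butyldiphenylsilyloxy)pentan-2-yl]pentanoic acid (epimer mixture at C5/C10)
Conditions: LDA (2.2 equiv), THF, −78 to 0 °C; then 6, −78 °C; aq. HCl
Reagents that add atoms: none
Why: Aldol-type addition of a carboxylic acid dianion to a methyl ketone forms C5–C10, and the new centres C5 and C10 are deliberately left uncontrolled because both are erased in step 5.

Step 4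
Reactants: 7 the aldol acid
Product: 9 4-hydroxy-4-methyl-3-[(2S)-5-(tert-butyldiphenylsilyloxy)pentan-2-yl]tetrahydro-2H-pyran-2-one (epimer mixture at C5/C10), via dihydroxy acid 8 (not isolated)
Conditions: H2 (1 atm), Pd/C, EtOAc, rt; filter; then PPTS (cat.), PhH, 50 °C
Reagents that add atoms: none
Why: Benzyl ether hydrogenolysis followed by acid-catalysed δ-lactonisation ties O–C8 to C6, which will hold C9 and C6 on the same side of the future alkene.

Step 5
Reactants: 9 the β-hydroxy-δ-lactone
Product: 11 4-methyl-3-[(2S)-5-(tert-butyldiphenylsilyloxy)pentan-2-yl]-5,6-dihydro-2H-pyran-2-one, via tertiary acetate 10 (not isolated)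
Conditions: Ac2O, Et3N, DMAP, CH2Cl2, rt; then DBU, PhMe, 60 °C
Reagents that add atoms: none
Why: Acetylation and E1cB elimination through the lactone enolate place the alkene regiospecifically at C5=C10, and the ring fixes its Z geometry from both epimers.

Step 6
Reactants: 11 the unsaturated δ-lactone
Product: 12 4-methyl-3-[(2S)-5-(tert-butyldiphenylsilyloxy)pentan-2-yl]-5,6-dihydro-2H-pyran-2-ol (anomer mixture)
Conditions: DIBAL-H (1.1 equiv), CH2Cl2, −78 °C; Rochelle salt
Reagents that add atoms: none
Why: Partial reduction of a lactone with DIBAL-H stops at the aluminium lactolate at low temperature, and the lactol is the ring-closed form of the (Z)-hydroxy enal (C6 aldehyde).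

Step 7
Reactants: 12 the lactol; 13 propargylboronic acid pinacol ester
Product: 14 (3Z,5S)-3-methyl-4-[(2S)-5-(tert-butyldiphenylsilyloxy)pentan-2-yl]octa-3,6,7-triene-1,5-diol
Conditions: 13 (1.5 equiv), (S)-TRIP (10 mol %), 4 Å MS, PhMe, −20 °C to rt
Reagents that add atoms: none
Why: Chiral phosphoric acid-catalysed propargylboration (SE2′, closed six-membered transition state) of the open hydroxy-enal tautomer should give the allenyl carbinol, with the catalyst enantiomer chosen for Si-face attack so that C6 is set as S independently of the remote C4.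

Step 8
Reactants: 14 the allenyl diol
Product: 15 the bis(triethylsilyl) ether of 14
Conditions: TESOTf (2.5 equiv), 2,6-lutidine, CH2Cl2, −78 to 0 °C
Reagents that add atoms: triethylsilyl trifluoromethanesulfonate (TESOTf) CC[Si](CC)(CC)OS(=O)(=O)C(F)(F)F
Why: Silylation with a silyl triflate under non-nucleophilic base covers the hindered, acid-sensitive C6 carbinol as well as the primary C8 alcohol.

Step 9
Reactants: 15 the bis-TES ether
Product: 16 (3Z,5S)-3-methyl-4-[(2S)-5-(tert-butyldiphenylsilyloxy)pentan-2-yl]-5-(triethylsilyloxy)octa-3,6,7-trienal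
Conditions: (COCl)2, DMSO, CH2Cl2, −78 to −40 °C; then Et3N, −78 to 0 °C
Reagents that add atoms: none
Why: Swern oxidation acts directly on the unhindered primary TES ether, whereas the secondary TES and the TBDPS ether stay, and the low temperature should keep C5=C10 out of conjugation.

Step 10
Reactants: 16 the allenyl aldehyde
Product: 17 (3aR,4S,7aR)-6-methyl-3-methylidene-5-[(2S)-5-(tert-butyldiphenylsilyloxy)pentan-2-yl]-4-(triethylsilyloxy)-3a,4,7,7a-tetrahydro-1-benzofuran-2(3H)-one
Conditions: Mo(CO)6 (1.2 equiv), DMSO (10 equiv), PhMe, 100 °C, Ar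
Reagents that add atoms: molybdenum hexacarbonyl (CO source) [Mo].[C-]#[O+].[C-]#[O+].[C-]#[O+].[C-]#[O+].[C-]#[O+].[C-]#[O+]
Why: This is a hetero-Pauson–Khand reaction, a (2+2+1) of the internal allene π-bond C7=C11, the aldehyde C8=O and CO, a reaction type known to turn allenyl aldehydes into cis-fused bicyclic α-methylene-γ-butyrolactones with five- and six-membered carbocycles. Mo(0), freed from CO ligands by DMSO, binds both π-systems and couples them oxidatively to an oxamolybdacyclopentane (C7–C8 bond), CO then inserts into the Mo–C11 bond, and reductive elimination closes C12–O. Ring B closes in a 6-exo sense on the allene (C11 stays outside ring B), helped by the Z-C5=C10 bond that holds C6 and C9 on one side, and the lactone closes by reductive elimination from the acyl metallacycle. C7 and C8 are set together because the metallacycle can only be cis-fused to the forming six-membered ring (H7 and H8 cis), and C6 controls the face: in the reactive rotamer C6–H lies in the allene plane, the tether atom C5 sits on the Mo-bound face and the bulky OTES points away, which should put C7–C11 trans to C6–O. The step needs selectivity for the internal over the terminal allene bond, secured by the six- versus seven-membered ring closure, and it needs an inert C5=C10 and a non-basic medium so that the β,γ-unsaturated aldehyde is neither conjugated nor loses the C6 oxygen, which the poor silanolate leaving group supports. Because ring B appears at its final oxidation level, no cyclic C6 or C8 ketone that could aromatise is ever formed.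

Step 11
Reactants: 17 the bis-silylated bicyclic lactone
Product: 18 britannilactone, (3aS,4S,7aR)-4-hydroxy-5-[(2S)-5-hydroxypentan-2-yl]-6-methyl-3-methylidene-3a,4,7,7a-tetrahydro-1-benzofuran-2(3H)-one
Conditions: HF·pyridine, pyridine, THF, 0 °C to rt
Reagents that add atoms: none
Why: Fluoride-mediated desilylation in a buffered, weakly acidic medium removes TES and TBDPS without the base-induced Michael addition or translactonisation that the α-methylene lactone would suffer.

Step 12
Reactants: 18 britannilactone
Product: 19 target, (3aR,4S,7aR)-6-methyl-3-methylidene-5-[(2S)-5-(isobutyryloxy)pentan-2-yl]-2-oxo-2,3,3a,4,7,7a-hexahydro-1-benzofuran-4-yl isobutyrate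
Conditions: (iPrCO)2O, Et3N, DMAP (cat.), CH2Cl2, 0 °C to rt
Reagents that add atoms: isobutyric anhydride CC(C)C(=O)OC(=O)C(C)C
Why: DMAP-catalysed double acylation installs both identical esters (O–C1 and O–C6) in one operation with retention at C6.

## Compound list

1 | (S)-citronellic acid, (3S)-3,7-dimethyloct-6-enoic acid | OC(=O)C[C@@H](C)CCC=C(C)C | starting material
2 | (3S)-3-methyl-6-oxohexanoic acid | OC(=O)C[C@@H](C)CCC=O | intermediate
3 | (3S)-6-hydroxy-3-methylhexanoic acid | OC(=O)C[C@@H](C)CCCO | intermediate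
4 | tert-butyldiphenylsilyl (3S)-6-(tert-butyldiphenylsilyloxy)-3-methylhexanoate | CC(C)(C)[Si](c1ccccc1)(c1ccccc1)OC(=O)C[C@@H](C)CCCO[Si](c1ccccc1)(c1ccccc1)C(C)(C)C | intermediate
5 | (3S)-6-(tert-butyldiphenylsilyloxy)-3-methylhexanoic acid | OC(=O)C[C@@H](C)CCCO[Si](c1ccccc1)(c1ccccc1)C(C)(C)C | intermediate
6 | 4-(benzyloxy)butan-2-one | CC(=O)CCOCc1ccccc1 | starting material
7 | 5-(benzyloxy)-3-hydroxy-3-methyl-2-[(2S)-5-(tert-butyldiphenylsilyloxy)pentan-2-yl]pentanoic acid (C5/C10 epimers) | OC(=O)C([C@@H](C)CCCO[Si](c1ccccc1)(c1ccccc1)C(C)(C)C)C(C)(O)CCOCc1ccccc1 | intermediate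
8 | 3,5-dihydroxy-3-methyl-2-[(2S)-5-(tert-butyldiphenylsilyloxy)pentan-2-yl]pentanoic acid (C5/C10 epimers) | OC(=O)C([C@@H](C)CCCO[Si](c1ccccc1)(c1ccccc1)C(C)(C)C)C(C)(O)CCO | intermediate
9 | 4-hydroxy-4-methyl-3-[(2S)-5-(tert-butyldiphenylsilyloxy)pentan-2-yl]tetrahydro-2H-pyran-2-one (C5/C10 epimers) | O=C1OCCC(C)(O)C1[C@@H](C)CCCO[Si](c2ccccc2)(c2ccccc2)C(C)(C)C | intermediate
10 | 4-acetoxy-4-methyl-3-[(2S)-5-(tert-butyldiphenylsilyloxy)pentan-2-yl]tetrahydro-2H-pyran-2-one (C5/C10 epimers) | O=C1OCCC(C)(OC(C)=O)C1[C@@H](C)CCCO[Si](c2ccccc2)(c2ccccc2)C(C)(C)C | intermediate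
11 | 4-methyl-3-[(2S)-5-(tert-butyldiphenylsilyloxy)pentan-2-yl]-5,6-dihydro-2H-pyran-2-one | O=C1OCCC(C)=C1[C@@H](C)CCCO[Si](c2ccccc2)(c2ccccc2)C(C)(C)C | intermediate
12 | 4-methyl-3-[(2S)-5-(tert-butyldiphenylsilyloxy)pentan-2-yl]-5,6-dihydro-2H-pyran-2-ol (anomers) | OC1OCCC(C)=C1[C@@H](C)CCCO[Si](c2ccccc2)(c2ccccc2)C(C)(C)C | intermediate
13 | propargylboronic acid pinacol ester | C#CCB1OC(C)(C)C(C)(C)O1 | starting material
14 | (3Z,5S)-3-methyl-4-[(2S)-5-(tert-butyldiphenylsilyloxy)pentan-2-yl]octa-3,6,7-triene-1,5-diol | OCC/C(C)=C(/[C@@H](C)CCCO[Si](c1ccccc1)(c1ccccc1)C(C)(C)C)[C@@H](O)C=C=C | intermediate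
15 | 1,5-bis(triethylsilyl) ether of 14 | CC[Si](CC)(CC)OCC/C(C)=C(/[C@@H](C)CCCO[Si](c1ccccc1)(c1ccccc1)C(C)(C)C)[C@@H](O[Si](CC)(CC)CC)C=C=C | intermediate
16 | (3Z,5S)-3-methyl-4-[(2S)-5-(tert-butyldiphenylsilyloxy)pentan-2-yl]-5-(triethylsilyloxy)octa-3,6,7-trienal | O=CC/C(C)=C(/[C@@H](C)CCCO[Si](c1ccccc1)(c1ccccc1)C(C)(C)C)[C@@H](O[Si](CC)(CC)CC)C=C=C | intermediate
17 | (3aR,4S,7aR)-bicyclic α-methylene lactone with 6-OTES and 1-OTBDPS | C=C1C(=O)O[C@@H]2CC(C)=C([C@@H](C)CCCO[Si](c3ccccc3)(c3ccccc3)C(C)(C)C)[C@@H](O[Si](CC)(CC)CC)[C@H]12 | intermediate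
18 | britannilactone (C1-OH, C6-OH) | C=C1C(=O)O[C@@H]2CC(C)=C([C@@H](C)CCCO)[C@@H](O)[C@H]12 | intermediate
19 | 1,6-O,O-diisobutyrylbritannilactone (CNP0509808.1) | C=C1C(=O)O[C@@H]2CC(C)=C([C@@H](C)CCCOC(=O)C(C)C)[C@@H](OC(=O)C(C)C)[C@H]12 | target

## Step count

Total step count: 12. Longest linear sequence: 12 steps (1 to 19).

## Steps most likely to fail

**Step 10.** Three processes may interfere:
- poor facial selectivity at C7 relative to C6;
- migration of C5=C10 into conjugation with the aldehyde;
- vinylogous loss of the C6 oxygen at 100 °C.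

The fallback splits the one-step cycloaddition into a room-temperature carbocyclisation and a separate carbonylation. It sets out from 16. Pd(0)-catalysed silastannylation of the allene with Bu3Sn–SiMe3, followed by in-situ intramolecular allylstannane addition to the aldehyde, should give the cis-hydroxy vinylsilane F1. Iododesilylation (NIS, MeCN) gives the vinyl iodide F2. Pd(0)-catalysed carbonylative lactonisation (CO 1 atm, Et3N) comes back to the route at 17. If only the C6/C7 relation is wrong, the sequence is run with the C6 epimer, and C6 is inverted at the end by a Mitsunobu reaction with isobutyric acid.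

**Step 7.** Two processes may interfere:
- slow opening of the lactol together with low reactivity of the hindered tetrasubstituted enal;
- eroded catalyst control.

The fallback builds the allene in two stages from an alkyne. It sets out from 12. Zn–ProPhenol-catalysed asymmetric addition of trimethylsilylacetylene (Me2Zn, PhMe) gives the silyl propargylic diol F3. K2CO3 in MeOH gives the terminal alkyne F4. Crabbé homologation ((CH2O)n, CuI, dicyclohexylamine, dioxane, reflux) comes back to the route at 14.

**Step 3.** Enolisation of ketone 6 by the strongly basic dianion, followed by β-elimination of benzyl alkoxide, may compete with addition. The fallback forms C8–C9 last instead of bringing it in with the ketone. It sets out from 5. The dianion is added to acetone to give the β-hydroxy acid F5. Dehydration (Ac2O, then DBU) gives the 2-substituted 3-methylbut-2-enoic acid F6. A second double deprotonation removes a proton from the methyl group cis to the carboxylate. γ-Hydroxymethylation with paraformaldehyde then gives the (Z)-δ-hydroxy acid F7, in which α-attack is blocked by the fully substituted C5. F7 lactonises on acidification and comes back to the route at 11.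

## Further compounds

F1 | step 10 | cis-hydroxy vinylsilane (C8-OH, C7-C(=CH2)SiMe3, 6-OTES, 1-OTBDPS) | O[C@@H]1CC(C)=C([C@@H](C)CCCO[Si](c2ccccc2)(c2ccccc2)C(C)(C)C)[C@@H](O[Si](CC)(CC)CC)[C@@H]1C(=C)[Si](C)(C)C
F2 | step 10 | cis-hydroxy vinyl iodide (C8-OH, C7-C(=CH2)I, 6-OTES, 1-OTBDPS) | O[C@@H]1CC(C)=C([C@@H](C)CCCO[Si](c2ccccc2)(c2ccccc2)C(C)(C)C)[C@@H](O[Si](CC)(CC)CC)[C@@H]1C(=C)I
F3 | step 7 | (Z)-silyl propargylic diol (C6 carbinol bearing C≡C–SiMe3) | OCC/C(C)=C(/[C@@H](C)CCCO[Si](c1ccccc1)(c1ccccc1)C(C)(C)C)[C@@H](O)C#C[Si](C)(C)C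
F4 | step 7 | (Z)-terminal propargylic diol | OCC/C(C)=C(/[C@@H](C)CCCO[Si](c1ccccc1)(c1ccccc1)C(C)(C)C)[C@@H](O)C#C
F5 | step 3 | 3-hydroxy-3-methyl-2-[(2S)-5-(tert-butyldiphenylsilyloxy)pentan-2-yl]butanoic acid (C5 epimers) | OC(=O)C([C@@H](C)CCCO[Si](c1ccccc1)(c1ccccc1)C(C)(C)C)C(C)(C)O
F6 | step 3 | 3-methyl-2-[(2S)-5-(tert-butyldiphenylsilyloxy)pentan-2-yl]but-2-enoic acid | OC(=O)C([C@@H](C)CCCO[Si](c1ccccc1)(c1ccccc1)C(C)(C)C)=C(C)C
F7 | step 3 | (Z)-5-hydroxy-3-methyl-2-[(2S)-5-(tert-butyldiphenylsilyloxy)pentan-2-yl]pent-2-enoic acid | OCC/C(C)=C(/[C@@H](C)CCCO[Si](c1ccccc1)(c1ccccc1)C(C)(C)C)C(=O)O
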